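**Retrosynthetic overview** (labdane numbering: ring A = C1–C5 and C10, ring B = C5–C10)
1. Target 25 comes from the 18-nor β-keto ester 21 by late decoration of ring A: C18 methyl from the α face, axial C3 alcohol, acetate, desilylation.
2. Enabling feature: in ring A the acceptor carbon C4 (between the C3 oxygen and the C19 ester) lies 1,3 to the methyl-bearing quaternary C10 across C5, and ring B carries the C8=C17 methylene next to C9. A retrosynthetic C4–C10 bond therefore gives the acceptor-activated bicyclo[3.1.0]hexanone 19 with a (Z)-allylsilane chain on C5.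
3. Key step: a Lewis acid breaks C4–C10. The cyclopentanone C3–C2–C1–C10–C4 grows to six-membered ring A by taking in C5, while C9 attacks C10 and closes ring B. C9, C10, the trans fusion and the exocyclic alkene arise together.
4. Ring order: cyclopentanone and cyclopropane form first (step 10, copper carbene addition within the open-chain diazo ester 18). Ring A (enlargement) and ring B (closure) then form together in step 11.
5. 18 comes from two iterative Claisen rearrangements that set both trisubstituted alkenes. They start from aldehyde 3 of (S)-citronellol, whose carbons become C9 and C11–C16 and whose stereocentre becomes C13.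

Key step: step 11

The bis(oxazoline) ligand is defined as the enantiomer that delivers the (1R,5R,6R) series in step 10; both enantiomers are equally available.

**Step 1**
Reactants: 1 (S)-(−)-citronellol
Product: 2 (S)-citronellyl tert-butyldiphenylsilyl ether
Conditions: TBDPSCl, imidazole, DMF, 0 °C → rt
Reagents that add atoms: tert-butyl(chloro)diphenylsilane, CC(C)(C)[Si](Cl)(c1ccccc1)c1ccccc1
Why: Standard silyl ether protection of the primary alcohol (future C15–OH); TBDPS should survive Grignard reagents, hot weak acid, NaH and the Lewis acid of step 11, can be removed at the end beside an acetate, and leaves C13 untouched.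

**Step 2**
Reactants: 2 (S)-citronellyl tert-butyldiphenylsilyl ether
Product: 3 (S)-6-[(tert-butyldiphenylsilyl)oxy]-4-methylhexanal
Conditions: O3, CH2Cl2, −78 °C; then Me2S, −78 °C → rt
Reagents that add atoms: ozone, [O-][O+]=O
Why: Ozonolysis with reductive work-up cleaves the only C=C bond and turns the former olefinic CH of citronellol into the aldehyde carbon that becomes C9.

**Step 3**
Reactants: 3 (S)-6-[(tert-butyldiphenylsilyl)oxy]-4-methylhexanal; 4 (2-bromoallyl)trimethylsilane
Product: 6 (6S)-8-[(tert-butyldiphenylsilyl)oxy]-6-methyl-2-[(trimethylsilyl)methyl]oct-1-en-3-ol (both carbinol epimers), via vinyl Grignard reagent 5 (not isolated)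
Conditions: 4, Mg, THF, reflux; then 3, THF, −78 → 0 °C; H2O quench
Reagents that add atoms: (2-bromoallyl)trimethylsilane (4), C=C(Br)C[Si](C)(C)C
Why: Grignard 1,2-addition of the α-(silylmethyl)vinyl nucleophile installs C7, C8 and C17 with silicon already on C17; the new carbinol centre needs no control because step 4 erases it.

**Step 4**
Reactants: 6 allylic alcohol; 7 trimethyl orthoacetate
Product: 9 methyl (4Z,8S)-10-[(tert-butyldiphenylsilyl)oxy]-8-methyl-4-[(trimethylsilyl)methyl]dec-4-enoate, via ketene acetal 8 (not isolated)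
Conditions: 7 (excess), EtCO2H (cat.), toluene, 110 °C, MeOH distilled off
Reagents that add atoms: trimethyl orthoacetate (7), CC(OC)(OC)OC
Why: The Johnson–Claisen rearrangement runs through a chair transition state with the C11 chain equatorial and should place C7 trans to C11 (Z by CIP because of silicon); the weak acid catalyst should leave the allylsilane intact.

**Step 5**
Reactants: 9 methyl ester
Product: 10 (4Z,8S)-10-[(tert-butyldiphenylsilyl)oxy]-8-methyl-4-[(trimethylsilyl)methyl]dec-4-enal
Conditions: DIBAL-H (1.05 equiv), CH2Cl2, −78 °C; aqueous work-up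
Reagents that add atoms: none
Why: Partial ester reduction with DIBAL-H at low temperature should stop at the aldehyde (future C5); silyl ether and allylsilane are inert.

**Step 6**
Reactants: 10 aldehyde; 11 isopropenylmagnesium bromide
Product: 12 (6Z,10S)-12-[(tert-butyldiphenylsilyl)oxy]-2,10-dimethyl-6-[(trimethylsilyl)methyl]dodeca-1,6-dien-3-ol (both carbinol epimers)
Conditions: 11 (THF solution), THF, −78 → 0 °C; H2O quench
Reagents that add atoms: isopropenylmagnesium bromide (11), C=C(C)[Mg]Br
Why: Grignard 1,2-addition brings in C10, C20 and C1; the carbinol centre is erased in step 7 and needs no control.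

**Step 7**
Reactants: 12 allylic alcohol; 13 2-methoxypropene
Product: 15 (5E,9Z,13S)-15-[(tert-butyldiphenylsilyl)oxy]-5,13-dimethyl-9-[(trimethylsilyl)methyl]pentadeca-5,9-dien-2-one, via allyl isopropenyl ether 14 (not isolated)
Conditions: 13 (excess), PPTS (cat.), toluene, 120 °C, sealed tube
Reagents that add atoms: 2-methoxypropene (13), C=C(C)OC
Why: In the Saucy–Marbet variant of the Claisen rearrangement, enol ether exchange gives 14, whose chair-like [3,3] shift with the C6 chain equatorial should give the E alkene C5=C10 and the methyl ketone C2–C3(=O)–C4.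

**Step 8**
Reactants: 15 methyl ketone; 16 dimethyl carbonate
Product: 17 methyl (6E,10Z,14S)-16-[(tert-butyldiphenylsilyl)oxy]-6,14-dimethyl-3-oxo-10-[(trimethylsilyl)methyl]hexadeca-6,10-dienoate
Conditions: NaH (2.2 equiv), 16, THF, reflux; AcOH quench
Reagents that add atoms: dimethyl carbonate (16), COC(=O)OC
Why: Claisen-type C-acylation of the methyl ketone under equilibrating conditions should occur at the less hindered methyl terminus (C4) and is driven by formation of the stabilised β-keto ester enolate.

**Step 9**
Reactants: 17 β-keto ester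
Product: 18 methyl (6E,10Z,14S)-16-[(tert-butyldiphenylsilyl)oxy]-2-diazo-6,14-dimethyl-3-oxo-10-[(trimethylsilyl)methyl]hexadeca-6,10-dienoate
Conditions: p-ABSA, Et3N, MeCN, 0 °C → rt
Reagents that add atoms: 4-acetamidobenzenesulfonyl azide, CC(=O)Nc1ccc(cc1)S(=O)(=O)N=[N+]=[N-]
Why: Regitz diazo transfer onto the active methylene C4 is mild and should not touch the alkenes, the allylsilane or the silyl ether.

**Step 10**
Reactants: 18 α-diazo-β-keto ester
Product: 19 methyl (1R,5R,6R)-6-{(3Z,7S)-9-[(tert-butyldiphenylsilyl)oxy]-7-methyl-3-[(trimethylsilyl)methyl]non-3-en-1-yl}-5-methyl-2-oxobicyclo[3.1.0]hexane-1-carboxylate (chain exo)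
Conditions: [Cu(MeCN)4]PF6 (5 mol %), 2,2'-isopropylidenebis(4-tert-butyl-2-oxazoline) (6 mol %; ligand enantiomer chosen for the 1R,5R,6R product), toluene, 50 °C, slow addition of 18
Reagents that add atoms: none
Why: In this Cu(I)/bis(oxazoline)-catalysed asymmetric intramolecular cyclopropanation of an α-diazo-β-keto ester the carbene adds suprafacially to the proximal E alkene (five-membered ring closure should outrun attack at the remote allylsilane), so the alkene geometry fixes the relative configuration (chain exo, cis to the methyl group) and the ligand fixes the absolute configuration at C4, C5 and C10.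

**Step 11**
Reactants: 19 bicyclo[3.1.0]hexanone
Product: 21 methyl (13S)-15-[(tert-butyldiphenylsilyl)oxy]-3-oxo-18-norlabd-8(17)-en-19-oate (keto–enol mixture; C4 not fixed), via silyl enol ether 20 (not isolated)
Conditions: Sc(OTf)3 (10 mol %), 2,6-di-tert-butyl-4-methylpyridine (20 mol %), CH2Cl2, −20 °C → rt; then THF/H2O, citric acid (cat.)
Reagents that add atoms: none
Why: Sc(III) chelates the C3 ketone and the C19 ester and polarises the bond C4–C10 (C4 as stabilised β-keto ester carbanion, C10 as methyl-bearing tertiary cation); the γ-carbon C9 of the tethered allylsilane attacks C10 anti to the departing C4, the β-silyl cation at C8 collapses to the C8=C17 methylene, and the silyl group ends on O3 (20), which turns the catalyst over. The closest known reaction types are olefin participation in the acid-promoted opening of 6-alkenylbicyclo[3.1.0]hexan-2-ones to decalones and the allylsilane-terminated (Hosomi–Sakurai type) cation–olefin cyclisation. Ring A is not closed but enlarged: loss of the zero-atom bridge C4–C10 turns the cyclopentanone C3–C2–C1–C10–C4 into the cyclohexanone C3–C2–C1–C10–C5–C4 by taking in C5, while ring B closes in a 6-exo-tet mode at C10 that is 6-endo with respect to the C8=C9 π bond. C10 is set by inversion and C5 keeps its cyclopropane configuration, so the exo (E-alkene derived) chain translates stereospecifically into the trans fusion (10β-CH3, 5α-H); C9 is set by the chair-like transition state together with the Z-allylsilane geometry, which places C11 equatorial (9α-H). The step needs cleavage of C4–C10 rather than C4–C5 and a single alkene regioisomer: C10 is the only fully alkyl-substituted, cation-stabilising cyclopropane carbon and the only one that the four-atom tether can reach from the back side, and the β-silicon effect fixes the alkene at C8(17). C4 stays enolisable and is set in step 12.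

**Step 12**
Reactants: 21 18-nor β-keto ester
Product: 22 methyl (13S)-15-[(tert-butyldiphenylsilyl)oxy]-3-oxolabd-8(17)-en-19-oate
Conditions: MeI, K2CO3, acetone, rt → 40 °C
Reagents that add atoms: iodomethane, CI
Why: In this C-alkylation of the β-keto ester enolate MeI should approach from the α face, anti to the axial C10 methyl group that screens the β face, which makes the new methyl group equatorial (C18) and leaves the ester axial (C19).

**Step 13**
Reactants: 22 3-ketone
Product: 23 methyl (13S)-15-[(tert-butyldiphenylsilyl)oxy]-3α-hydroxylabd-8(17)-en-19-oate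
Conditions: L-Selectride, THF, −78 °C; then NaOH, H2O2, 0 °C
Reagents that add atoms: none
Why: Under steric approach control the bulky trialkylborohydride should attack the cyclohexanone from the equatorial direction and give the axial 3α-alcohol (3R); the hindered ester, silyl ether and alkene should be inert at −78 °C.

**Step 14**
Reactants: 23 3α-alcohol
Product: 24 methyl (13S)-3α-acetoxy-15-[(tert-butyldiphenylsilyl)oxy]labd-8(17)-en-19-oate
Conditions: Ac2O, DMAP (cat.), pyridine, rt → 40 °C
Reagents that add atoms: acetic anhydride, CC(=O)OC(C)=O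
Why: DMAP-catalysed acylation esterifies the only free hydroxyl group with retention at C3.

**Step 15**
Reactants: 24 silyl ether
Product: 25 methyl (13S)-3α-acetoxy-15-hydroxylabd-8(17)-en-19-oate (CNP0230414.1)
Conditions: HF·pyridine, pyridine, THF, 0 °C → rt
Reagents that add atoms: none
Why: Fluoride-mediated Si–O cleavage under buffered conditions should free the C15 alcohol without touching the acetate, the methyl ester or the exocyclic alkene.

**Compound list**
1 | (S)-(−)-citronellol | CC(C)=CCC[C@H](C)CCO | starting material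
2 | (S)-citronellyl TBDPS ether | CC(C)=CCC[C@H](C)CCO[Si](c1ccccc1)(c1ccccc1)C(C)(C)C | intermediate
3 | (S)-6-(TBDPS-oxy)-4-methylhexanal | O=CCC[C@H](C)CCO[Si](c1ccccc1)(c1ccccc1)C(C)(C)C | intermediate
4 | (2-bromoallyl)trimethylsilane | C=C(Br)C[Si](C)(C)C | starting material
5 | [1-(trimethylsilylmethyl)vinyl]magnesium bromide | C=C([Mg]Br)C[Si](C)(C)C | intermediate
6 | (6S)-8-(TBDPS-oxy)-6-methyl-2-[(trimethylsilyl)methyl]oct-1-en-3-ol, both carbinol epimers | C=C(C[Si](C)(C)C)C(O)CC[C@H](C)CCO[Si](c1ccccc1)(c1ccccc1)C(C)(C)C | intermediate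
7 | trimethyl orthoacetate | CC(OC)(OC)OC | starting material
8 | mixed ketene acetal of 6 | C=C(OC)OC(CC[C@H](C)CCO[Si](c1ccccc1)(c1ccccc1)C(C)(C)C)C(=C)C[Si](C)(C)C | intermediate
9 | methyl (4Z,8S)-10-(TBDPS-oxy)-8-methyl-4-[(trimethylsilyl)methyl]dec-4-enoate | COC(=O)CC/C(C[Si](C)(C)C)=C/CC[C@H](C)CCO[Si](c1ccccc1)(c1ccccc1)C(C)(C)C | intermediate
10 | (4Z,8S)-10-(TBDPS-oxy)-8-methyl-4-[(trimethylsilyl)methyl]dec-4-enal | O=CCC/C(C[Si](C)(C)C)=C/CC[C@H](C)CCO[Si](c1ccccc1)(c1ccccc1)C(C)(C)C | intermediate
11 | isopropenylmagnesium bromide | C=C(C)[Mg]Br | starting material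
12 | (6Z,10S)-12-(TBDPS-oxy)-2,10-dimethyl-6-[(trimethylsilyl)methyl]dodeca-1,6-dien-3-ol, both carbinol epimers | C=C(C)C(O)CC/C(C[Si](C)(C)C)=C/CC[C@H](C)CCO[Si](c1ccccc1)(c1ccccc1)C(C)(C)C | intermediate
13 | 2-methoxypropene | C=C(C)OC | starting material
14 | allyl isopropenyl ether of 12 | C=C(C)OC(CC/C(C[Si](C)(C)C)=C/CC[C@H](C)CCO[Si](c1ccccc1)(c1ccccc1)C(C)(C)C)C(C)=C | intermediate
15 | (5E,9Z,13S)-15-(TBDPS-oxy)-5,13-dimethyl-9-[(trimethylsilyl)methyl]pentadeca-5,9-dien-2-one | CC(=O)CC/C(C)=C/CC/C(C[Si](C)(C)C)=C/CC[C@H](C)CCO[Si](c1ccccc1)(c1ccccc1)C(C)(C)C | intermediate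
16 | dimethyl carbonate | COC(=O)OC | starting material
17 | methyl (6E,10Z,14S)-16-(TBDPS-oxy)-6,14-dimethyl-3-oxo-10-[(trimethylsilyl)methyl]hexadeca-6,10-dienoate | COC(=O)CC(=O)CC/C(C)=C/CC/C(C[Si](C)(C)C)=C/CC[C@H](C)CCO[Si](c1ccccc1)(c1ccccc1)C(C)(C)C | intermediate
18 | 2-diazo derivative of 17 | COC(=O)C(=[N+]=[N-])C(=O)CC/C(C)=C/CC/C(C[Si](C)(C)C)=C/CC[C@H](C)CCO[Si](c1ccccc1)(c1ccccc1)C(C)(C)C | intermediate
19 | methyl (1R,5R,6R)-6-{(3Z,7S)-9-(TBDPS-oxy)-7-methyl-3-[(trimethylsilyl)methyl]non-3-en-1-yl}-5-methyl-2-oxobicyclo[3.1.0]hexane-1-carboxylate | COC(=O)[C@@]12C(=O)CC[C@]1(C)[C@H]2CC/C(C[Si](C)(C)C)=C/CC[C@H](C)CCO[Si](c3ccccc3)(c3ccccc3)C(C)(C)C | intermediate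
20 | C3 trimethylsilyl enol ether of 21 | C=C1CC[C@@H]2[C@](C)(CCC(O[Si](C)(C)C)=C2C(=O)OC)[C@H]1CC[C@H](C)CCO[Si](c3ccccc3)(c3ccccc3)C(C)(C)C | intermediate
21 | methyl (13S)-15-(TBDPS-oxy)-3-oxo-18-norlabd-8(17)-en-19-oate (C4 enolisable) | C=C1CC[C@@H]2[C@](C)(CCC(=O)C2C(=O)OC)[C@H]1CC[C@H](C)CCO[Si](c3ccccc3)(c3ccccc3)C(C)(C)C | intermediate
22 | methyl (13S)-15-(TBDPS-oxy)-3-oxolabd-8(17)-en-19-oate | C=C1CC[C@@H]2[C@](C)(CCC(=O)[C@]2(C)C(=O)OC)[C@H]1CC[C@H](C)CCO[Si](c3ccccc3)(c3ccccc3)C(C)(C)C | intermediate
23 | methyl (13S)-15-(TBDPS-oxy)-3α-hydroxylabd-8(17)-en-19-oate | C=C1CC[C@@H]2[C@](C)(CC[C@@H](O)[C@]2(C)C(=O)OC)[C@H]1CC[C@H](C)CCO[Si](c3ccccc3)(c3ccccc3)C(C)(C)C | intermediate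
24 | methyl (13S)-3α-acetoxy-15-(TBDPS-oxy)labd-8(17)-en-19-oate | C=C1CC[C@@H]2[C@](C)(CC[C@@H](OC(C)=O)[C@]2(C)C(=O)OC)[C@H]1CC[C@H](C)CCO[Si](c3ccccc3)(c3ccccc3)C(C)(C)C | intermediate
25 | methyl (13S)-3α-acetoxy-15-hydroxylabd-8(17)-en-19-oate | C=C1CC[C@@H]2[C@](C)(CC[C@@H](OC(C)=O)[C@]2(C)C(=O)OC)[C@H]1CC[C@H](C)CCO | target

Total step count: 15. Longest linear sequence: 15 steps (from 1).

**Steps most likely to fail**

First, step 11.
- Risk: ionisation at C10 may be followed by proton loss instead of C–C bond formation.
- Risk: the allylsilane may be protodesilylated by adventitious acid before the cyclopropane is activated.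
- Risk: the Lewis acidity needed to break C4–C10 may be more than the allylsilane tolerates.
- Fallback: ring enlargement and ring closure are separated.
  - It sets out from 19. Bromotrimethylsilane (2,6-di-tert-butyl-4-methylpyridine, CH2Cl2, −78 °C) should open the same C4–C10 bond, with bromide at the tertiary carbon and silicon on O3.
  - This gives methyl (5S,6S)-5-bromo-5-methyl-6-{(3Z,7S)-9-(TBDPS-oxy)-7-methyl-3-[(trimethylsilyl)methyl]non-3-en-1-yl}-2-(trimethylsilyloxy)cyclohex-1-ene-1-carboxylate F1.
  - Halophilic activation of the tertiary bromide with AgOTf at −78 °C should then generate the C10 cation under non-acidic conditions. The allylsilane closes ring B to 20, and aqueous work-up comes back to the route at 21.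

Second, step 10.
- Risk: enantioface discrimination at the trisubstituted alkene may be poor with the small methyl ester.
- Risk: because C13 is remote, the wrong core series would travel on as a diastereomer that is hard to remove. Carbene dimerisation may also compete.
- Fallback: stereocontrol by the catalyst is given up in favour of a resolution.
  - It sets out from 18. Achiral Rh2(OAc)4 (CH2Cl2, slow addition) should give 19 together with methyl (1S,5S,6S)-6-{(3Z,7S)-9-(TBDPS-oxy)-7-methyl-3-[(trimethylsilyl)methyl]non-3-en-1-yl}-5-methyl-2-oxobicyclo[3.1.0]hexane-1-carboxylate F2.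
  - The two differ in the whole bicyclic core. They are separated by preparative chromatography on a chiral stationary phase, and the route is rejoined at 19.

Third, step 13.
- Risk: facial selectivity may be poor, because the axial C19 ester screens the side from which the bulky hydride has to come.
- Risk: the β-alkoxy ester may open in a retro-aldol sense during work-up.
- Fallback: substrate control is replaced by catalyst control.
  - It sets out from 22. A Corey–Bakshi–Shibata reduction with the (S)-methyl oxazaborolidine and catecholborane (toluene, −78 °C) is used. Catecholborane is chosen because BH3 would hydroborate the methylene group.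
  - The catalyst should tell the quaternary C4 from the methylene C2 and deliver hydride to the face that gives the 3R alcohol. The route is rejoined at 23, and no new compound arises (F0).

**Further compounds**
F1 | step 11 | methyl (5S,6S)-5-bromo-5-methyl-6-{(3Z,7S)-9-(TBDPS-oxy)-7-methyl-3-[(trimethylsilyl)methyl]non-3-en-1-yl}-2-(trimethylsilyloxy)cyclohex-1-ene-1-carboxylate | COC(=O)C1=C(O[Si](C)(C)C)CC[C@](C)(Br)[C@H]1CC/C(C[Si](C)(C)C)=C/CC[C@H](C)CCO[Si](c2ccccc2)(c2ccccc2)C(C)(C)C
F2 | step 10 | methyl (1S,5S,6S)-6-{(3Z,7S)-9-(TBDPS-oxy)-7-methyl-3-[(trimethylsilyl)methyl]non-3-en-1-yl}-5-methyl-2-oxobicyclo[3.1.0]hexane-1-carboxylate | COC(=O)[C@]12C(=O)CC[C@@]1(C)[C@@H]2CC/C(C[Si](C)(C)C)=C/CC[C@H](C)CCO[Si](c3ccccc3)(c3ccccc3)C(C)(C)C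
F0 | step 13 | none | none
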